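## Retrosynthetic overview

1. Macrocarpal H ⇐ tris‑O‑methyl, bis(silyloxymethyl)aryl decalone; end‑game is C4 methylenation, benzylic oxidation to the two CHO groups, and thiolate O‑demethylation.
2. C1′ stereocentre ⇐ SN1 methallylation (1,3‑allylic‑strain control) of the carbinol made from aryllithium (from **24**) and decalone aldehyde **18** (fragment coupling, C1′–Ar).
3. Decalone **18** ⇐ ring B closed by an intramolecular Mukaiyama aldol condensation (C5–C6) of the silyl enol ether from Cu‑catalysed conjugate addition (C9–C10, quaternary C10) of the Grignard of **14** to enone **7**.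
4. Enone **7** ⇐ organocatalytic Michael addition, intramolecular aldol condensation, then β‑methylation/Saegusa; chain **14** ⇐ Evans acetalisation and MeMgBr; aryl **24** ⇐ phloroglucinol.
5. Ring order: ring A (aldol condensation, step 3), then ring B (Mukaiyama aldol, step 12); the aromatic ring is carried intact.

Assumptions: positions are cited in eudesmane numbering (ring A = C1–C5, C10; ring B = C5–C10; C11 = carbinol carbon; C1′ = benzylic carbon). The organocatalyst and the Evans auxiliary are purchased. Carbinol **25** is used as its C1′‑epimer mixture, since both epimers give the same cation.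

## Branch A – ring A enone

**Step 1**
Reactants: **1** 3‑(benzyloxy)propan‑1‑ol
Product: **2** 3‑(benzyloxy)propanal
Conditions: TEMPO (cat.), PhI(OAc)2, CH2Cl2, rt
Reagents that add atoms: none
Why: TEMPO/BAIB oxidation of a primary alcohol stops cleanly at the aldehyde.

**Step 2**
Reactants: **2**; **3** methyl vinyl ketone
Product: **4** (2S)‑2‑[(benzyloxy)methyl]‑5‑oxohexanal
Conditions: (S)‑2‑(methoxydiphenylmethyl)pyrrolidine (5 mol%), ethyl 3,4‑dihydroxybenzoate (20 mol%), neat, 4 °C
Reagents that add atoms: none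
Why: Enamine‑catalysed asymmetric Michael addition; MVK attacks the E‑enamine on the face away from the diarylmethyl group, setting the future C1 stereocentre.

**Step 3**
Reactants: **4**
Product: **5** (4R)‑4‑[(benzyloxy)methyl]cyclohex‑2‑en‑1‑one
Conditions: LiOH·H2O (cat.), i‑PrOH, rt
Reagents that add atoms: none
Why: Intramolecular aldol condensation (Robinson‑type closure of ring A); only the methyl‑ketone enolate attacking the aldehyde gives a six‑membered ring, and the stereocentre is not involved.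

**Step 4**
Reactants: **5**
Product: **6** {[(3S,4R)‑4‑[(benzyloxy)methyl]‑3‑methylcyclohex‑1‑en‑1‑yl]oxy}trimethylsilane (3,4‑trans)
Conditions: Me2CuLi, TMSCl, Et3N, THF, −78 °C
Reagents that add atoms: lithium dimethylcuprate, [Li+].C[Cu-]C; TMSCl, C[Si](C)(C)Cl
Why: Gilman conjugate addition with enolate trapping; methyl adds trans to the C4 substituent, and this new centre is removed in the next step.

**Step 5**
Reactants: **6**
Product: **7** (4R)‑4‑[(benzyloxy)methyl]‑3‑methylcyclohex‑2‑en‑1‑one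
Conditions: Pd(OAc)2, MeCN, rt
Reagents that add atoms: none
Why: Saegusa–Ito oxidation; β‑hydride elimination is only possible from the methyl‑bearing carbon, giving the β‑methyl enone.

## Branch B – C6–C9 chain with C7 and the carbinol carbon

**Step 6**
Reactants: **9** (4S)‑4‑benzyl‑1,3‑oxazolidin‑2‑one; **8** 4‑chlorobutanoyl chloride
Product: **10** (4S)‑4‑benzyl‑3‑(4‑chlorobutanoyl)‑1,3‑oxazolidin‑2‑one
Conditions: n‑BuLi, THF, −78 °C; then **8**
Reagents that add atoms: none
Why: N‑acylation of the lithiated Evans auxiliary.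

**Step 7**
Reactants: **10**
Product: **11** (4S)‑4‑benzyl‑3‑[(2R)‑4‑chloro‑2‑(dimethoxymethyl)butanoyl]‑1,3‑oxazolidin‑2‑one
Conditions: TiCl4, i‑Pr2NEt, CH2Cl2, 0 °C; then HC(OMe)3
Reagents that add atoms: trimethyl orthoformate, COC(OC)OC
Why: Evans titanium‑enolate reaction with an orthoester; the chelated Z‑enolate is attacked by MeO–CH=OMe+ on the face opposite the benzyl group, setting C7.

**Step 8**
Reactants: **11**
Product: **12** methyl (2R)‑4‑chloro‑2‑(dimethoxymethyl)butanoate
Conditions: MeOMgBr (MeMgBr/MeOH), CH2Cl2, 0 °C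
Reagents that add atoms: methanol, CO
Why: Mild transesterification removes the auxiliary without epimerising the α‑centre.

**Step 9**
Reactants: **12**
Product: **13** (3S)‑5‑chloro‑3‑(dimethoxymethyl)‑2‑methylpentan‑2‑ol
Conditions: MeMgBr (3 equiv), CeCl3, THF, −78 → 0 °C, cold quench
Reagents that add atoms: methylmagnesium bromide, C[Mg]Br
Why: Double Grignard addition to the ester builds the hydroxyisopropyl group; CeCl3 suppresses enolisation and the primary chloride is inert at this temperature.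

**Step 10**
Reactants: **13**
Product: **14** {[(3S)‑5‑chloro‑3‑(dimethoxymethyl)‑2‑methylpentan‑2‑yl]oxy}triethylsilane
Conditions: TESOTf, 2,6‑lutidine, CH2Cl2, −78 °C
Reagents that add atoms: TESOTf, CC[Si](CC)(CC)OS(=O)(=O)C(F)(F)F
Why: Silylation of the tertiary alcohol, which must be masked for Grignard formation and the later Lewis‑acid steps.

## Fragment union and ring B

**Step 11**
Reactants: **14**; **7**
Product: **15** {[(3S,4R)‑4‑[(benzyloxy)methyl]‑3‑[(3S)‑3‑(dimethoxymethyl)‑4‑methyl‑4‑(triethylsilyloxy)pentyl]‑3‑methylcyclohex‑1‑en‑1‑yl]oxy}trimethylsilane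
Conditions: **14**, Mg, THF, 50 °C; then CuBr·SMe2 (10 mol%), TMSCl, HMPA, **7**, THF, −78 → −40 °C
Reagents that add atoms: TMSCl, C[Si](C)(C)Cl
Why: Cu‑catalysed conjugate addition (Nakamura–Kuwajima conditions); the primary Grignard adds to the β‑carbon anti to the adjacent pseudoaxial CH2OBn group, creating quaternary C10 and a regiodefined silyl enol ether.

**Step 12**
Reactants: **15**
Product: **16** (4R,4aS,7R)‑4‑[(benzyloxy)methyl]‑4a‑methyl‑7‑[2‑(triethylsilyloxy)propan‑2‑yl]‑3,4,4a,5,6,7‑hexahydronaphthalen‑1(2H)‑one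
Conditions: TMSOTf (cat.), CH2Cl2, −78 °C; then DBU, PhMe, 80 °C
Reagents that add atoms: none
Why: Intramolecular Mukaiyama aldol of the silyl enol ether onto the acetal‑derived oxocarbenium closes ring B (C5–C6), and E1cB loss of MeOH gives the enone; C7 is never enolised.

**Step 13**
Reactants: **16**
Product: **17** (4R,4aS,7R,8aR)‑4‑(hydroxymethyl)‑4a‑methyl‑7‑[2‑(triethylsilyloxy)propan‑2‑yl]octahydronaphthalen‑1(2H)‑one (trans‑fused)
Conditions: H2 (1 atm), Pd(OH)2/C, EtOAc, rt
Reagents that add atoms: none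
Why: Catalytic hydrogenation adds H to C5 from the α‑face opposite the angular methyl (C5 is also epimerisable to the more stable trans‑decalone), and the benzyl ether is hydrogenolysed in the same operation.

**Step 14**
Reactants: **17**
Product: **18** (1R,4aR,6R,8aS)‑8a‑methyl‑4‑oxo‑6‑[2‑(triethylsilyloxy)propan‑2‑yl]decahydronaphthalene‑1‑carbaldehyde
Conditions: Dess–Martin periodinane, NaHCO3, CH2Cl2, 0 °C → rt
Reagents that add atoms: none
Why: Dess–Martin oxidation of the primary alcohol; the C1 formyl group is already in the thermodynamically preferred equatorial (β) position.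

## Branch C – aryl fragment

**Step 15**
Reactants: **19** phloroglucinol
Product: **20** 2,4,6‑trihydroxybenzene‑1,3‑dicarbaldehyde
Conditions: POCl3 (2.2 equiv), DMF, dioxane, rt; H2O
Reagents that add atoms: DMF, CN(C)C=O; water, O
Why: Double Vilsmeier–Haack formylation of the highly activated ring.

**Step 16**
Reactants: **20**
Product: **21** 2,4,6‑trimethoxybenzene‑1,3‑dicarbaldehyde
Conditions: MeI, K2CO3, DMF, 50 °C
Reagents that add atoms: iodomethane, CI
Why: Williamson O‑methylation protects the three phenols for the organolithium and Lewis‑acid chemistry.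

**Step 17**
Reactants: **21**
Product: **22** 5‑bromo‑2,4,6‑trimethoxybenzene‑1,3‑dicarbaldehyde
Conditions: NBS, MeCN, rt
Reagents that add atoms: N‑bromosuccinimide, O=C1CCC(=O)N1Br
Why: Electrophilic aromatic bromination at the only free position, which is ortho/para to three OMe groups and meta to both CHO groups.

**Step 18**
Reactants: **22**
Product: **23** (5‑bromo‑2,4,6‑trimethoxy‑1,3‑phenylene)dimethanol
Conditions: NaBH4, MeOH/THF, 0 °C
Reagents that add atoms: none
Why: Borohydride reduction masks the formyl groups at the alcohol oxidation level.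

**Step 19**
Reactants: **23**
Product: **24** [(5‑bromo‑2,4,6‑trimethoxy‑1,3‑phenylene)bis(methyleneoxy)]bis(triisopropylsilane)
Conditions: TIPSCl, imidazole, DMF, rt
Reagents that add atoms: TIPSCl, CC(C)[Si](Cl)(C(C)C)C(C)C
Why: Bulky silyl ethers survive aryllithium formation and resist Lewis‑acid ionisation.

## Coupling and end‑game

**Step 20**
Reactants: **24**; **18**
Product: **25** (4R,4aS,7R,8aR)‑4‑{hydroxy[2,4,6‑trimethoxy‑3,5‑bis(triisopropylsilyloxymethyl)phenyl]methyl}‑4a‑methyl‑7‑[2‑(triethylsilyloxy)propan‑2‑yl]octahydronaphthalen‑1(2H)‑one (C1′ epimers)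
Conditions: **24**, t‑BuLi (2 equiv), THF, −78 °C; then **18**, −78 °C
Reagents that add atoms: none
Why: Br/Li exchange followed by 1,2‑addition to the aldehyde, which is far more electrophilic than the flanked ring ketone; the carbinol configuration is irrelevant.

**Step 21**
Reactants: **25**
Product: **26** (4S,4aS,7R,8aR)‑4‑{(1S)‑3‑methyl‑1‑[2,4,6‑trimethoxy‑3,5‑bis(triisopropylsilyloxymethyl)phenyl]but‑3‑en‑1‑yl}‑4a‑methyl‑7‑[2‑(triethylsilyloxy)propan‑2‑yl]octahydronaphthalen‑1(2H)‑one
Conditions: methallyl‑TMS (5 equiv), BF3·OEt2, CH2Cl2, −78 → −40 °C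
Reagents that add atoms: (2‑methylallyl)trimethylsilane, C=C(C)C[Si](C)(C)C
Why: SN1 (Hosomi–Sakurai‑type) allylation of the aryl‑stabilised cation; 1,3‑allylic strain places C1–H in the aryl plane and the allylsilane attacks the face anti to quaternary C10 (C2 side), giving (S)‑C1′.

**Step 22**
Reactants: **26**
Product: **27** (4S,4aS,7R,8aR)‑4‑{(1S)‑3‑methyl‑1‑[2,4,6‑trimethoxy‑3,5‑bis(triisopropylsilyloxymethyl)phenyl]butyl}‑4a‑methyl‑7‑[2‑(triethylsilyloxy)propan‑2‑yl]octahydronaphthalen‑1(2H)‑one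
Conditions: H2 (1 atm), Pd/C, EtOAc, rt
Reagents that add atoms: none
Why: Hydrogenation of the unhindered 1,1‑disubstituted alkene gives the isobutyl group, done before the exocyclic methylene exists.

**Step 23**
Reactants: **27**
Product: **28** triethyl{2‑[(2R,4aS,8S,8aS)‑8‑{(1S)‑3‑methyl‑1‑[2,4,6‑trimethoxy‑3,5‑bis(triisopropylsilyloxymethyl)phenyl]butyl}‑8a‑methyl‑5‑methylidenedecahydronaphthalen‑2‑yl]propan‑2‑yloxy}silane
Conditions: Ph3PCH3Br, KOt‑Bu, PhMe, 80 °C
Reagents that add atoms: methylenetriphenylphosphorane, [CH2-][P+](c1ccccc1)(c1ccccc1)c1ccccc1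
Why: Wittig methylenation of the C4 ketone; any base‑induced equilibration at C5 favours the trans ring fusion.

**Step 24**
Reactants: **28**
Product: **29** 2‑[(2R,4aS,8S,8aS)‑8‑{(1S)‑1‑[3,5‑bis(hydroxymethyl)‑2,4,6‑trimethoxyphenyl]‑3‑methylbutyl}‑8a‑methyl‑5‑methylidenedecahydronaphthalen‑2‑yl]propan‑2‑ol
Conditions: TBAF, THF, rt → 40 °C
Reagents that add atoms: none
Why: Fluoride cleaves both TIPS ethers and the tertiary TES ether in one operation.

**Step 25**
Reactants: **29**
Product: **30** 5‑{(1S)‑1‑[(1S,4aS,6R,8aS)‑6‑(2‑hydroxypropan‑2‑yl)‑8a‑methyl‑4‑methylidenedecahydronaphthalen‑1‑yl]‑3‑methylbutyl}‑2,4,6‑trimethoxybenzene‑1,3‑dicarbaldehyde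
Conditions: MnO2 (excess), CH2Cl2, rt
Reagents that add atoms: none
Why: MnO2 oxidises only the two benzylic alcohols, leaving the tertiary alcohol and the alkene untouched.

**Step 26**
Reactants: **30**
Product: **31** Macrocarpal H
Conditions: p‑TolSLi (excess), HMPA/PhMe, 110 °C; aqueous acid work‑up
Reagents that add atoms: none
Why: Thiolate SN2 O‑demethylation; all three methyl ethers are activated by ortho/para formyl groups, and the basic conditions spare the tertiary alcohol and exocyclic alkene.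

## Compound list

1 | 3‑(benzyloxy)propan‑1‑ol | OCCCOCc1ccccc1 | starting material
2 | 3‑(benzyloxy)propanal | O=CCCOCc1ccccc1 | intermediate
3 | methyl vinyl ketone | CC(=O)C=C | starting material
4 | (2S)‑2‑[(benzyloxy)methyl]‑5‑oxohexanal | CC(=O)CC[C@@H](COCc1ccccc1)C=O | intermediate
5 | (4R)‑4‑[(benzyloxy)methyl]cyclohex‑2‑en‑1‑one | O=C1CC[C@@H](COCc2ccccc2)C=C1 | intermediate
6 | {[(3S,4R)‑4‑[(benzyloxy)methyl]‑3‑methylcyclohex‑1‑en‑1‑yl]oxy}trimethylsilane | C[Si](C)(C)OC1=C[C@@H](C)[C@H](COCc2ccccc2)CC1 | intermediate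
7 | (4R)‑4‑[(benzyloxy)methyl]‑3‑methylcyclohex‑2‑en‑1‑one | O=C1CC[C@@H](COCc2ccccc2)C(C)=C1 | intermediate
8 | 4‑chlorobutanoyl chloride | ClCCCC(Cl)=O | starting material
9 | (4S)‑4‑benzyl‑1,3‑oxazolidin‑2‑one | O=C1OC[C@H](Cc2ccccc2)N1 | starting material
10 | (4S)‑4‑benzyl‑3‑(4‑chlorobutanoyl)‑1,3‑oxazolidin‑2‑one | O=C1OC[C@H](Cc2ccccc2)N1C(=O)CCCCl | intermediate
11 | (4S)‑4‑benzyl‑3‑[(2R)‑4‑chloro‑2‑(dimethoxymethyl)butanoyl]‑1,3‑oxazolidin‑2‑one | O=C1OC[C@H](Cc2ccccc2)N1C(=O)[C@H](CCCl)C(OC)OC | intermediate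
12 | methyl (2R)‑4‑chloro‑2‑(dimethoxymethyl)butanoate | COC(=O)[C@H](CCCl)C(OC)OC | intermediate
13 | (3S)‑5‑chloro‑3‑(dimethoxymethyl)‑2‑methylpentan‑2‑ol | CC(C)(O)[C@H](CCCl)C(OC)OC | intermediate
14 | {[(3S)‑5‑chloro‑3‑(dimethoxymethyl)‑2‑methylpentan‑2‑yl]oxy}triethylsilane | CC[Si](CC)(CC)OC(C)(C)[C@H](CCCl)C(OC)OC | intermediate
15 | silyl enol ether from conjugate addition (name in step 11) | C[Si](C)(C)OC1=C[C@@](C)(CC[C@@H](C(C)(C)O[Si](CC)(CC)CC)C(OC)OC)[C@H](COCc2ccccc2)CC1 | intermediate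
16 | bicyclic enone (name in step 12; 1β‑CH2OBn, 10β‑Me, 7β‑side chain, Δ5) | O=C1CC[C@@H](COCc2ccccc2)[C@]2(C)CC[C@@H](C(C)(C)O[Si](CC)(CC)CC)C=C12 | intermediate
17 | trans‑decalone alcohol (name in step 13; 5α‑H) | O=C1CC[C@@H](CO)[C@]2(C)CC[C@@H](C(C)(C)O[Si](CC)(CC)CC)C[C@@H]12 | intermediate
18 | trans‑decalone aldehyde (name in step 14; 1β‑CHO) | O=C1CC[C@@H](C=O)[C@]2(C)CC[C@@H](C(C)(C)O[Si](CC)(CC)CC)C[C@@H]12 | intermediate
19 | phloroglucinol | Oc1cc(O)cc(O)c1 | starting material
20 | 2,4,6‑trihydroxybenzene‑1,3‑dicarbaldehyde | O=Cc1c(O)cc(O)c(C=O)c1O | intermediate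
21 | 2,4,6‑trimethoxybenzene‑1,3‑dicarbaldehyde | COc1cc(OC)c(C=O)c(OC)c1C=O | intermediate
22 | 5‑bromo‑2,4,6‑trimethoxybenzene‑1,3‑dicarbaldehyde | COc1c(Br)c(OC)c(C=O)c(OC)c1C=O | intermediate
23 | (5‑bromo‑2,4,6‑trimethoxy‑1,3‑phenylene)dimethanol | COc1c(Br)c(OC)c(CO)c(OC)c1CO | intermediate
24 | bis‑TIPS ether of 23 | COc1c(Br)c(OC)c(CO[Si](C(C)C)(C(C)C)C(C)C)c(OC)c1CO[Si](C(C)C)(C(C)C)C(C)C | intermediate
25 | benzylic carbinol (C1′ epimers; name in step 20) | O=C1CC[C@@H](C(O)c3c(OC)c(CO[Si](C(C)C)(C(C)C)C(C)C)c(OC)c(CO[Si](C(C)C)(C(C)C)C(C)C)c3OC)[C@]2(C)CC[C@@H](C(C)(C)O[Si](CC)(CC)CC)C[C@@H]12 | intermediate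
26 | (1′S)‑methallyl adduct (name in step 21) | O=C1CC[C@@H]([C@H](CC(C)=C)c3c(OC)c(CO[Si](C(C)C)(C(C)C)C(C)C)c(OC)c(CO[Si](C(C)C)(C(C)C)C(C)C)c3OC)[C@]2(C)CC[C@@H](C(C)(C)O[Si](CC)(CC)CC)C[C@@H]12 | intermediate
27 | (1′S)‑isobutyl decalone (name in step 22) | O=C1CC[C@@H]([C@H](CC(C)C)c3c(OC)c(CO[Si](C(C)C)(C(C)C)C(C)C)c(OC)c(CO[Si](C(C)C)(C(C)C)C(C)C)c3OC)[C@]2(C)CC[C@@H](C(C)(C)O[Si](CC)(CC)CC)C[C@@H]12 | intermediate
28 | 4(15)‑methylene compound, fully silylated (name in step 23) | C=C1CC[C@@H]([C@H](CC(C)C)c3c(OC)c(CO[Si](C(C)C)(C(C)C)C(C)C)c(OC)c(CO[Si](C(C)C)(C(C)C)C(C)C)c3OC)[C@]2(C)CC[C@@H](C(C)(C)O[Si](CC)(CC)CC)C[C@@H]12 | intermediate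
29 | triol (name in step 24) | C=C1CC[C@@H]([C@H](CC(C)C)c3c(OC)c(CO)c(OC)c(CO)c3OC)[C@]2(C)CC[C@@H](C(C)(C)O)C[C@@H]12 | intermediate
30 | tri‑O‑methyl macrocarpal H (name in step 25) | C=C1CC[C@@H]([C@H](CC(C)C)c3c(OC)c(C=O)c(OC)c(C=O)c3OC)[C@]2(C)CC[C@@H](C(C)(C)O)C[C@@H]12 | intermediate
31 | Macrocarpal H: 5‑{(1S)‑1‑[(1S,4aS,6R,8aS)‑6‑(2‑hydroxypropan‑2‑yl)‑8a‑methyl‑4‑methylidenedecahydronaphthalen‑1‑yl]‑3‑methylbutyl}‑2,4,6‑trihydroxybenzene‑1,3‑dicarbaldehyde | C=C1CC[C@@H]([C@H](CC(C)C)c2c(O)c(C=O)c(O)c(C=O)c2O)[C@]2(C)CC[C@@H](C(C)(C)O)C[C@@H]12 | target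

## Summary

Total steps: 26.

Longest linear sequence: 16 steps (steps 1–5 → 11–14 → 20–26; the chain branch 6–10 → 11–14 → 20–26 is the same length). That is 16/26 ≈ 0.62 of the total.

Three steps most likely to fail, each with a fallback that changes the approach:

- **Step 11** (conjugate addition forming quaternary C10 next to the C1 stereocentre; hindered, selectivity rests on the anti rule). Fallback: drop the C9–C10 fragment union and build the decalin from (R)‑Wieland–Miescher ketone (intramolecular aldol with the proline enantiomer required for this configuration sets C10). Then homologate the C1 ketone by methylenation/hydroboration–oxidation, introduce C4=O by deconjugative ketalisation/hydroboration–oxidation, and build the C7 side chain by TosMIC, MeLi, MeMgBr.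
- **Step 21** (SN1 methallylation on a hexasubstituted arene whose OMe groups are twisted, with two benzylic silyl ethers present). Fallback: couple **18** with plain 2,4,6‑trimethoxyphenyllithium, which gives a far better stabilised cation with no competing benzylic ethers. After methallylation and hydrogenation, introduce the formyl groups late: NBS dibromination before the Wittig step, then double Br/Li exchange and DMF after it.
- **Step 20** (di‑ortho‑substituted aryllithium adding to a neopentyl‑type aldehyde next to a ketone). Fallback: oxidise **18** to the acid (Pinnick), convert to the Weinreb amide, acylate the aryllithium to the aryl ketone and reduce with NaBH4 to carbinol **25**; the carbinol configuration is irrelevant for step 21.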